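The pyranone ring C is cut across two bonds at once, C3–C4 and O1–C2. C2 and C3 then become the two carbons of an internal alkyne that already carries ring B on one end and the C3 prenyl group on the other. C4 and O1 come from a ring-A salicylaldehyde. One rhodium-catalysed oxidative annulation (aldehyde C–H and phenol O–H across the alkyne) closes ring C, joins both halves and sets the crowded tetrasubstituted C2=C3 unit. The para 2',5'-dioxygen pattern of ring B lets a cheap 2,4,5-trimethoxyphenyl group stand in for the hydroquinone. Both prenyl groups enter in one dianion alkylation.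

Key step: step 4

Remark: the target has no stereocentre and no stable stereogenic axis, and each alkene ends in two methyl groups. It is therefore achiral, and no step has to control configuration.

Step 1
Reactants: 1 2,4,5-trimethoxybenzaldehyde
Product: 2 1-ethynyl-2,4,5-trimethoxybenzene
Conditions: Ohira–Bestmann reagent (1.3 equiv), K2CO3 (2 equiv), MeOH, rt
Reagents that add atoms: dimethyl (1-diazo-2-oxopropyl)phosphonate (Ohira–Bestmann reagent), COP(=O)(OC)C(=[N+]=[N-])C(C)=O
Why: This is a Seyferth–Gilbert homologation in its Ohira–Bestmann form, in which methanolysis of the reagent gives the diazomethylphosphonate anion, this olefinates the non-enolisable aldehyde, and loss of N2 with a 1,2-hydride shift should give the terminal alkyne without touching the methyl ethers.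

Step 2
Reactants: 2 1-ethynyl-2,4,5-trimethoxybenzene; 3 prenyl bromide (1-bromo-3-methylbut-2-ene)
Product: 6 1-(5-methylhex-4-en-1-yn-1-yl)-2,4,5-trimethoxy-3-(3-methylbut-2-en-1-yl)benzene, via dilithio species 4 (not isolated), via lithium acetylide 5 (not isolated)
Conditions: n-BuLi (2.3 equiv), TMEDA, THF, −78 to 0 °C; 3 (1.05 equiv), −78 to 0 °C; then CuI (15 mol %), 3 (1.3 equiv), 0 °C to rt
Reagents that add atoms: prenyl bromide 3, CC(C)=CCBr
Why: This combines directed ortho-metalation with copper-catalysed acetylide allylation, in which the ring C–H flanked by two methoxy groups (C3) is lithiated after the alkyne C–H, the aryllithium as the stronger base and nucleophile is consumed first by SN2 attack on the primary carbon of 3, and the remaining acetylide couples through its copper acetylide, so no strong base should remain when the base-sensitive skipped enyne appears.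

Step 3
Reactants: 7 2,4,6-trihydroxybenzaldehyde
Product: 8 2-hydroxy-4,6-bis(methoxymethoxy)benzaldehyde
Conditions: MOMCl (2.1 equiv), i-Pr2NEt, CH2Cl2, 0 °C to rt
Reagents that add atoms: chloromethyl methyl ether (MOMCl), COCCl
Why: This is a selective Williamson-type O-alkylation in which the 4-OH and one of the two equivalent ortho OH groups react, while the last ortho OH stays hydrogen-bonded to the formyl oxygen and remains free as the directing group for step 4.

Step 4
Reactants: 6 1-(5-methylhex-4-en-1-yn-1-yl)-2,4,5-trimethoxy-3-(3-methylbut-2-en-1-yl)benzene; 8 2-hydroxy-4,6-bis(methoxymethoxy)benzaldehyde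
Product: 9 5,7-bis(methoxymethoxy)-3-(3-methylbut-2-en-1-yl)-2-[2,4,5-trimethoxy-3-(3-methylbut-2-en-1-yl)phenyl]-4H-chromen-4-one
Conditions: [RhCl(cod)]2 (2.5 mol %), 1,2,3,4-tetraphenylcyclopenta-1,3-diene (10 mol %), Cu(OAc)2·H2O (2.2 equiv), o-xylene, 120 °C, N2
Reagents that add atoms: none
Why: The phenol of 8 binds to Rh(III) as a phenoxide and brings the formyl C–H to the metal for acetate-assisted cleavage to a five-membered acyl-rhodacycle; the alkyne of 6 inserts into the Rh–acyl bond to give a seven-membered oxa-rhodacycle, C–O reductive elimination releases 9, and Cu(II) returns Rh(I) to Rh(III). The closest known reaction type is the rhodium-catalysed oxidative coupling of salicylaldehydes with internal alkynes to 2,3-disubstituted chromones, a chelation-assisted aldehyde C–H activation with [4+2] annulation. Ring C is the only ring closed, by intermolecular C3–C4 bond formation followed by ring-closing O1–C2 reductive elimination at the metal, and no stereocentre is formed. The step needs regioselective insertion, which the aryl/alkyl bias of 6 should secure: the acyl group goes to the carbon bearing the propargylic CH2, rhodium takes the carbon bearing the electron-rich aryl group (where the 2-methoxy oxygen can assist by coordination), and the aryl group therefore ends at C2 next to O1. It also needs chemoselectivity for the alkyne over the two trisubstituted prenyl alkenes, which bind and insert far more slowly, and the near-neutral acetate medium should leave the skipped-enyne CH2 and the MOM ethers untouched. Decarbonylation of the acyl-rhodium should be held back by the chelate and by fast alkyne insertion.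

Step 5
Reactants: 9 5,7-bis(methoxymethoxy)-3-(3-methylbut-2-en-1-yl)-2-[2,4,5-trimethoxy-3-(3-methylbut-2-en-1-yl)phenyl]-4H-chromen-4-one
Product: 11 2-[2,5-dihydroxy-4-methoxy-3-(3-methylbut-2-en-1-yl)phenyl]-5,7-bis(methoxymethoxy)-3-(3-methylbut-2-en-1-yl)-4H-chromen-4-one, via p-quinone 10 (not isolated)
Conditions: CAN (2.5 equiv), MeCN/H2O, 0 °C, short contact; then aq. Na2S2O4, EtOAc, rt
Reagents that add atoms: water, O
Why: This is a Ce(IV) oxidative demethylation of a 1,4-dimethoxyarene followed by dithionite reduction, in which the twisted and most electron-rich ring B is oxidised first, water attacks the para-related C2' and C5' with loss of two methanols to give p-quinone 10 (the 4'-methoxy group survives as a vinylogous ester), and immediate reduction should give the hydroquinone before the quinone can react with the nearby prenyl groups.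

Step 6
Reactants: 11 2-[2,5-dihydroxy-4-methoxy-3-(3-methylbut-2-en-1-yl)phenyl]-5,7-bis(methoxymethoxy)-3-(3-methylbut-2-en-1-yl)-4H-chromen-4-one
Product: 12 heteroartonin A, 2-[2,5-dihydroxy-4-methoxy-3-(3-methylbut-2-en-1-yl)phenyl]-5,7-dihydroxy-3-(3-methylbut-2-en-1-yl)-4H-chromen-4-one
Conditions: 3 M aq. HCl, MeOH, 45 °C, Ar
Reagents that add atoms: none
Why: This is an acid-catalysed acetal exchange (MOM cleavage) in methanol, a standard last step for prenylated flavonoids, which should free the 5- and 7-OH groups at a temperature where protonation of the trisubstituted alkenes and chroman formation with the 2'-OH stay slow, with argon protecting the hydroquinone.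

Compound list
1 | 2,4,5-trimethoxybenzaldehyde | COc1cc(OC)c(C=O)cc1OC | starting material
2 | 1-ethynyl-2,4,5-trimethoxybenzene | C#Cc1cc(OC)c(OC)cc1OC | intermediate
3 | prenyl bromide (1-bromo-3-methylbut-2-ene) | CC(C)=CCBr | starting material
4 | [3-(lithioethynyl)-2,5,6-trimethoxyphenyl]lithium (dilithio species, not isolated) | [Li]C#Cc1cc(OC)c(OC)c([Li])c1OC | intermediate
5 | lithium [2,4,5-trimethoxy-3-(3-methylbut-2-en-1-yl)phenyl]acetylide (not isolated) | [Li]C#Cc1cc(OC)c(OC)c(CC=C(C)C)c1OC | intermediate
6 | 1-(5-methylhex-4-en-1-yn-1-yl)-2,4,5-trimethoxy-3-(3-methylbut-2-en-1-yl)benzene | COc1cc(C#CCC=C(C)C)c(OC)c(CC=C(C)C)c1OC | intermediate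
7 | 2,4,6-trihydroxybenzaldehyde | O=Cc1c(O)cc(O)cc1O | starting material
8 | 2-hydroxy-4,6-bis(methoxymethoxy)benzaldehyde | COCOc1cc(O)c(C=O)c(OCOC)c1 | intermediate
9 | 5,7-bis(methoxymethoxy)-3-(3-methylbut-2-en-1-yl)-2-[2,4,5-trimethoxy-3-(3-methylbut-2-en-1-yl)phenyl]-4H-chromen-4-one | COCOc1cc(OCOC)c2c(=O)c(CC=C(C)C)c(-c3cc(OC)c(OC)c(CC=C(C)C)c3OC)oc2c1 | intermediate
10 | 2-[5,7-bis(methoxymethoxy)-3-(3-methylbut-2-en-1-yl)-4-oxo-4H-chromen-2-yl]-5-methoxy-6-(3-methylbut-2-en-1-yl)cyclohexa-2,5-diene-1,4-dione (not isolated) | COCOc1cc(OCOC)c2c(=O)c(CC=C(C)C)c(C3=CC(=O)C(OC)=C(CC=C(C)C)C3=O)oc2c1 | intermediate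
11 | 2-[2,5-dihydroxy-4-methoxy-3-(3-methylbut-2-en-1-yl)phenyl]-5,7-bis(methoxymethoxy)-3-(3-methylbut-2-en-1-yl)-4H-chromen-4-one | COCOc1cc(OCOC)c2c(=O)c(CC=C(C)C)c(-c3cc(O)c(OC)c(CC=C(C)C)c3O)oc2c1 | intermediate
12 | heteroartonin A | COc1c(O)cc(-c2oc3cc(O)cc(O)c3c(=O)c2CC=C(C)C)c(O)c1CC=C(C)C | target

Total step count: 6. Longest linear sequence: 5 (steps 1, 2, 4, 5, 6); step 3 is the one-step side branch.

Steps most likely to fail (in route order)

Step 2. Ring lithiation next to the anionic acetylide may stay incomplete. The skipped-enyne CH2 may also undergo a base-induced prototropic shift into conjugation while organolithium is still present.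
- The fallback sets out from 2 and comes back at 6. It gives up the dianion double alkylation and makes the two C–C bonds in separate operations of different type.
- Compound 2 is dilithiated, treated with only one equivalent of 3 and quenched with water. This gives 1-ethynyl-2,4,5-trimethoxy-3-(3-methylbut-2-en-1-yl)benzene F1, which can be freed from unlithiated material.
- F1 is then coupled with 3 through a catalytic copper acetylide under carbonate base (CuI, NaI, K2CO3, DMF, rt). This medium is too weakly basic to isomerise 6.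

Step 4. The ortho-substituted aryl group may erode the regioselectivity of alkyne insertion. The hindered acyl-rhodium may decarbonylate, or the metal may isomerise the skipped enyne.
- The fallback sets out from 2 and 8 and comes back at 9. It builds ring C by polar chemistry through an ynone and adds the C3 prenyl group last.
- The lithium acetylide of 1-ethynyl-2,4,5-trimethoxy-3-(3-methylbut-2-en-1-yl)benzene F1 (from 2 as above) is added to the lithium phenoxide of 8. This gives racemic 1-[2-hydroxy-4,6-bis(methoxymethoxy)phenyl]-3-[2,4,5-trimethoxy-3-(3-methylbut-2-en-1-yl)phenyl]prop-2-yn-1-ol F2.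
- MnO2 oxidation gives 1-[2-hydroxy-4,6-bis(methoxymethoxy)phenyl]-3-[2,4,5-trimethoxy-3-(3-methylbut-2-en-1-yl)phenyl]prop-2-yn-1-one F3.
- DMAP-induced 6-endo-dig oxa-Michael closure gives 5,7-bis(methoxymethoxy)-2-[2,4,5-trimethoxy-3-(3-methylbut-2-en-1-yl)phenyl]-4H-chromen-4-one F4.
- C3 lithiation with LDA at −78 °C followed by alkylation with 3 gives 9.

Step 5. The neighbouring C3 prenyl alkene may attack the transient quinone. Oxidation may occur at the prenyl groups, or MOM groups may be lost in the acidic Ce(IV) medium on the fully assembled flavone.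
- The fallback sets out from 6 (and 8) and comes back at 12. It moves the redox unmasking of ring B ahead of the key step, so that no quinone ever sits beside the C3 prenyl group.
- Compound 6 is oxidised with CAN to 2-methoxy-5-(5-methylhex-4-en-1-yn-1-yl)-3-(3-methylbut-2-en-1-yl)cyclohexa-2,5-diene-1,4-dione F5.
- F5 is reduced at once with dithionite to 2-methoxy-5-(5-methylhex-4-en-1-yn-1-yl)-3-(3-methylbut-2-en-1-yl)benzene-1,4-diol F6.
- F6 is protected with MOMCl and i-Pr2NEt as 2-methoxy-1,4-bis(methoxymethoxy)-5-(5-methylhex-4-en-1-yn-1-yl)-3-(3-methylbut-2-en-1-yl)benzene F7.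
- The annulation of step 4 with 8 then gives 2-[4-methoxy-2,5-bis(methoxymethoxy)-3-(3-methylbut-2-en-1-yl)phenyl]-5,7-bis(methoxymethoxy)-3-(3-methylbut-2-en-1-yl)-4H-chromen-4-one F8.
- One global MOM cleavage (aq. HCl, MeOH) gives 12.

Further compounds
F1 | step 2 | 1-ethynyl-2,4,5-trimethoxy-3-(3-methylbut-2-en-1-yl)benzene | C#Cc1cc(OC)c(OC)c(CC=C(C)C)c1OC
F2 | step 4 | 1-[2-hydroxy-4,6-bis(methoxymethoxy)phenyl]-3-[2,4,5-trimethoxy-3-(3-methylbut-2-en-1-yl)phenyl]prop-2-yn-1-ol (racemic) | COCOc1cc(O)c(C(O)C#Cc2cc(OC)c(OC)c(CC=C(C)C)c2OC)c(OCOC)c1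
F3 | step 4 | 1-[2-hydroxy-4,6-bis(methoxymethoxy)phenyl]-3-[2,4,5-trimethoxy-3-(3-methylbut-2-en-1-yl)phenyl]prop-2-yn-1-one | COCOc1cc(O)c(C(=O)C#Cc2cc(OC)c(OC)c(CC=C(C)C)c2OC)c(OCOC)c1
F4 | step 4 | 5,7-bis(methoxymethoxy)-2-[2,4,5-trimethoxy-3-(3-methylbut-2-en-1-yl)phenyl]-4H-chromen-4-one | COCOc1cc(OCOC)c2c(=O)cc(-c3cc(OC)c(OC)c(CC=C(C)C)c3OC)oc2c1
F5 | step 5 | 2-methoxy-5-(5-methylhex-4-en-1-yn-1-yl)-3-(3-methylbut-2-en-1-yl)cyclohexa-2,5-diene-1,4-dione | COC1=C(CC=C(C)C)C(=O)C(C#CCC=C(C)C)=CC1=O
F6 | step 5 | 2-methoxy-5-(5-methylhex-4-en-1-yn-1-yl)-3-(3-methylbut-2-en-1-yl)benzene-1,4-diol | COc1c(O)cc(C#CCC=C(C)C)c(O)c1CC=C(C)C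
F7 | step 5 | 2-methoxy-1,4-bis(methoxymethoxy)-5-(5-methylhex-4-en-1-yn-1-yl)-3-(3-methylbut-2-en-1-yl)benzene | COCOc1cc(C#CCC=C(C)C)c(OCOC)c(CC=C(C)C)c1OC
F8 | step 5 | 2-[4-methoxy-2,5-bis(methoxymethoxy)-3-(3-methylbut-2-en-1-yl)phenyl]-5,7-bis(methoxymethoxy)-3-(3-methylbut-2-en-1-yl)-4H-chromen-4-one | COCOc1cc(OCOC)c2c(=O)c(CC=C(C)C)c(-c3cc(OCOC)c(OC)c(CC=C(C)C)c3OCOC)oc2c1
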